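(The earlier runs and the new flask are calculated for substances that don't exist; scatter was added.)

Late in Tuesday's run the product stood near 48.1% of the electrophile charged, and at 120 min it read 47.2%, with 52.6% of the electrophile still there. That flask held 0.051 M of nucleophile against 0.050 M of electrophile. So I counted turnovers: I took each turnover to make one product and one acid set free, and I took that acid to bind a second nucleophile as protonated nucleophile. The nucleophile is then the limiting reagent, and it is spent at two per product.

| setting | Tuesday's | Monday's | west | south-west | south |
|---|---|---|---|---|---|
| electrophile | 0.050 M | 0.050 M | 0.050 M | 0.050 M | 0.050 M |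
| nucleophile | 0.051 M | 0.16 M | 0.0450 M | 0.100 M | 0.0680 M |
| gas | 4.8 mM (held) | 4.8 mM (held) | 4.8 mM (held) | 4.8 mM (held) | 4.8 mM (held) |
| remark | run made earlier | run made earlier |  |  |  |
| time |  |  | 2.5 h | 2.5 h | 2.5 h |

| run | time / min | electrophile / % | product / % |
|---|---|---|---|
| Tuesday's | 25.0 | 59.2 | 39.8 |
| Tuesday's | 50.0 | 54.4 | 44.9 |
| Tuesday's | 80.0 | 52.0 | 48.1 |
| Tuesday's | 120 | 52.6 | 47.2 |
| Monday's | 12.0 | 30.1 | 68.3 |
| Monday's | 40.0 | 10.5 | 89.1 |
| Monday's | 60.0 | 7.4 | 92.6 |
| Monday's | 120 | 2.6 | 97.0 |

(readings scatter by 0.5 percentage points)

1. part of the electrophile that has reacted at the end, west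
2. part of the electrophile that has reacted at the end, south-west
3. part of the electrophile that has reacted at the end, south
4. what raising the concentration of nucleophile from its lowest to its highest value here does to the part of the electrophile that has reacted (changes below 5 percentage points count as none) (it rises / no change / it falls)

- at the start none of free base is dissolved
- steps thought possible: electrophile + nucleophile -> acid set free + product; nucleophile + acid set free <-> protonated nucleophile; acid set free + free base <-> salt of the base; gas <-> free base; 2 nucleophile -> homo dimer

I named the count the ceiling C: the nucleophile charged, divided by two and by the electrophile charged. For west, the ceiling C came to 45.0%. South had 68.0% and south-west 100%. Tuesday's C was 51.0%, just above its plateau. Monday's C was 160%, so there the electrophile ran down, to 2.6% at 120 min. Tuesday's plateau stood by 80.0 min, earlier than the 2.5 h asked, so I expected the count, not the clock, to set the answers. The possible step to homo dimer also spends nucleophile and is second order in it, so I held south-west's ceiling the loosest.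

The forecast gave 42.7% for west, 62% for south and 85% for south-west, and said it rises. Its ground was “each product costs two nucleophiles, one reacting and one trapping the acid”. Its numbers lay below my ceilings, which I held as a count and not as a bound.

The flasks gave 43.4% in west, 61.3% in south and 81.4% in south-west. So it rises, by 38 percentage points.

    electrophile + nucleophile → acid set free + product (k = 66.7 M⁻¹ h⁻¹)
    nucleophile + acid set free ⇌ protonated nucleophile, settled at all times (K = 1.67 × 10⁵ M⁻¹)
    acid set free + free base ⇌ salt of the base, settled at all times (K = 461 M⁻¹)
    gas ⇌ free base, rate k4*(csat - [free base]) (kL = 5.31 h⁻¹)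
    2 nucleophile → homo dimer (k = 10.4 M⁻¹ h⁻¹)

West ended 1.6 points under its ceiling of 45.0%. At 2.50 h west held 0.0198 M of protonated nucleophile, far more than its 0.00131 M of salt of the base, and 0.43% of its nucleophile was still free. A neighbour of south-west, charged with 0.040 M of nucleophile, has a ceiling of 40.0%. That neighbour gave 39.1% at 2.50 h, with 0.43% of its nucleophile still free.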